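**Strategy.** Ring B of the target (numbered as a catechol: C1–OH, C2–O–aryl, Br on C3, C5, C6) is cut back to C2-symmetric 3,6-dibromocatechol (4). Its bromines sit on C3 and C6, the carbons flanking the two oxygens, which electrophilic bromination of catechol does not reach. These are the α-carbons of commercial cyclohexane-1,2-dione (1), an unsubstituted saturated six-membered 1,2-diketone. One operation with three equivalents of Br2 forms both C–Br bonds and aromatizes the ring. Monobenzylation, bromination para to the free OH, metal-free O-arylation with an iodonium salt carrying ring A, and BCl3 debenzylation complete the target.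

Key step: step 1

Remarks on the chemistry:
- The target is achiral. The stereogenic carbons of the transient bromodiones 2 and 3 are uncontrolled and disappear on aromatization.
- The spectator aryl of the iodonium salt is taken as 2,4,6-trimethoxyphenyl rather than a trialkylphenyl. A phenoxide may pick up an ortho-hindered but electronically neutral aryl, whereas the very electron-rich trimethoxyphenyl group stays on iodine.

Step 1
Reactants: 1 cyclohexane-1,2-dione
Product: 4 3,6-dibromobenzene-1,2-diol, via 3,6-dibromocyclohexane-1,2-dione 2 (not isolated), via 3,3,6-tribromocyclohexane-1,2-dione 3 (not isolated)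
Conditions: Br2 (2.0 equiv, slow addition), CHCl3/AcOH, 0 °C → rt; then Br2 (1.0 equiv), rt → 55 °C; aq. NaHSO3 work-up
Reagents that add atoms: bromine, BrBr
Why: The diketone reacts through its enol, so acid-catalysed enol bromination places one bromine on C3 and, after enolization toward the still unsubstituted side, one on C6 to give 2; the third equivalent brominates an α-carbon a second time to give 3, HBr is lost across C3–C4, and the resulting ene-dione is the keto tautomer of 4, which enolizes to the aromatic catechol with both C–Br bonds retained. The closest known reaction type is the halogenative aromatization of cyclohexane-1,2-diones and cyclohexanones to halogenated catechols and phenols by α-halogenation and dehydrohalogenation. No ring is closed, the existing six-membered carbocycle is dehydrogenated, and no stereocenter survives because the stereogenic CHBr carbons of 2 and 3 become sp2. The selectivity needed is α,α′- rather than α,α-dibromination before aromatization and no further bromination at C4/C5 afterwards: the first should be secured because an α-bromoketone enolizes more slowly toward its bromine-bearing carbon and the HBr formed equilibrates any geminal dibromide to the α,α′-isomer, the second by exact bromine stoichiometry added in portions, by the deactivation of 4 by its two bromines, and by a reductive work-up that returns any o-quinone to the catechol.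

Step 2
Reactants: 4 3,6-dibromobenzene-1,2-diol
Product: 5 2-(benzyloxy)-3,6-dibromophenol
Conditions: BnBr (1.0 equiv), K2CO3 (1.0 equiv), DMF, 0 °C → rt
Reagents that add atoms: benzyl bromide, BrCc1ccccc1
Why: Williamson ether synthesis in which the two hydroxyls are equivalent by symmetry, so no regiocontrol is needed, and one equivalent of base gives the hydrogen-bonded catechol monoanion, which should be alkylated once because the remaining hindered OH of 5 is less acidic and reacts more slowly.

Step 3
Reactants: 5 2-(benzyloxy)-3,6-dibromophenol
Product: 6 2-(benzyloxy)-3,4,6-tribromophenol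
Conditions: NBS (1.05 equiv), MeCN, 0 °C → rt, dark
Reagents that add atoms: N-bromosuccinimide, O=C1CCC(=O)N1Br
Why: Electrophilic aromatic bromination directed by the free OH, whose two ortho positions are occupied so that attack should go to its para carbon C4 (C5 of ring B in the target), while the alternative position is activated only by a benzyloxy group twisted out of conjugation by its two ortho neighbours.

Step 4
Reactants: 7 2,4-dibromophenol
Product: 8 2,4-dibromo-6-iodophenol
Conditions: NIS (1.05 equiv), TsOH·H2O (10 mol %), MeCN, rt
Reagents that add atoms: N-iodosuccinimide, O=C1CCC(=O)N1I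
Why: Electrophilic aromatic iodination of a phenol whose para and one ortho position carry bromine, so the only activated site left is C6.

Step 5
Reactants: 8 2,4-dibromo-6-iodophenol
Product: 9 1,5-dibromo-3-iodo-2-methoxybenzene
Conditions: MeI (1.5 equiv), K2CO3 (1.5 equiv), DMF, rt
Reagents that add atoms: iodomethane, CI
Why: Williamson O-methylation of an acidic trihalophenol, which is readily deprotonated by carbonate and has no competing nucleophilic site.

Step 6
Reactants: 9 1,5-dibromo-3-iodo-2-methoxybenzene
Product: 11 (3,5-dibromo-2-methoxyphenyl)(2,4,6-trimethoxyphenyl)iodonium 4-methylbenzenesulfonate, via hydroxy(tosyloxy)iodoarene 10 (not isolated)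
Conditions: mCPBA (1.1 equiv), TsOH·H2O (1.05 equiv), MeCN, 77 °C; then 1,3,5-trimethoxybenzene (1.05 equiv), 77 °C; Et2O trituration
Reagents that add atoms: p-toluenesulfonic acid monohydrate, Cc1ccc(cc1)S(O)(=O)=O.O; 1,3,5-trimethoxybenzene, COc1cc(OC)cc(OC)c1
Why: One-pot diaryliodonium synthesis in which peracid oxidation of the aryl iodide in the presence of TsOH gives the Koser-type trivalent iodine species 10, which is attacked in an electrophilic aromatic substitution by the highly nucleophilic trimethoxybenzene, while the halogen-deactivated ring of 9 does not compete.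

Step 7
Reactants: 6 2-(benzyloxy)-3,4,6-tribromophenol; 11 (3,5-dibromo-2-methoxyphenyl)(2,4,6-trimethoxyphenyl)iodonium 4-methylbenzenesulfonate
Product: 13 1-(benzyloxy)-2,3,5-tribromo-6-(3,5-dibromo-2-methoxyphenoxy)benzene, via aryloxy-λ3-iodane 12 (not isolated)
Conditions: t-BuOK (1.1 equiv), THF, 0 °C; then 11 (1.2 equiv), rt → 40 °C
Reagents that add atoms: none
Why: Metal-free O-arylation of a phenoxide with a diaryliodonium salt, in which the phenoxide replaces tosylate on trivalent iodine to give 12 and ligand coupling should then deliver the electron-poor, ortho-substituted dibromoanisyl group to oxygen and expel 2-iodo-1,3,5-trimethoxybenzene, a process known to tolerate di-ortho-substituted phenols and, lacking any transition metal, to leave all five C–Br bonds untouched.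

Step 8
Reactants: 13 1-(benzyloxy)-2,3,5-tribromo-6-(3,5-dibromo-2-methoxyphenoxy)benzene
Product: 15 2,3,5-tribromo-6-(3,5-dibromo-2-methoxyphenoxy)phenol, via aryl dichloroborinate 14 (not isolated)
Conditions: BCl3 (2.0 equiv), C6HMe5 (3.0 equiv), CH2Cl2, −78 °C; then H2O quench
Reagents that add atoms: none
Why: Lewis-acid debenzylation with a cation scavenger, in which BCl3 binds the hindered benzyloxy oxygen, the benzyl cation is captured by pentamethylbenzene in a Friedel–Crafts alkylation and the borinate 14 is hydrolysed on quenching, conditions under which the aryl methyl ether, the diaryl ether and the C–Br bonds should stay intact, whereas hydrogenolysis would strip bromine.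

**Compound list**

1 | cyclohexane-1,2-dione | O=C1CCCCC1=O | starting material
2 | 3,6-dibromocyclohexane-1,2-dione (cis/trans mixture, not isolated) | O=C1C(Br)CCC(Br)C1=O | intermediate
3 | 3,3,6-tribromocyclohexane-1,2-dione (racemic, not isolated) | O=C1C(Br)CCC(Br)(Br)C1=O | intermediate
4 | 3,6-dibromobenzene-1,2-diol (3,6-dibromocatechol) | Oc1c(Br)ccc(Br)c1O | intermediate
5 | 2-(benzyloxy)-3,6-dibromophenol | Oc1c(Br)ccc(Br)c1OCc1ccccc1 | intermediate
6 | 2-(benzyloxy)-3,4,6-tribromophenol | Oc1c(Br)cc(Br)c(Br)c1OCc1ccccc1 | intermediate
7 | 2,4-dibromophenol | Oc1ccc(Br)cc1Br | starting material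
8 | 2,4-dibromo-6-iodophenol | Oc1c(Br)cc(Br)cc1I | intermediate
9 | 1,5-dibromo-3-iodo-2-methoxybenzene | COc1c(Br)cc(Br)cc1I | intermediate
10 | (3,5-dibromo-2-methoxyphenyl)(hydroxy)(tosyloxy)-λ3-iodane (not isolated) | COc1c(Br)cc(Br)cc1I(O)OS(=O)(=O)c1ccc(C)cc1 | intermediate
11 | (3,5-dibromo-2-methoxyphenyl)(2,4,6-trimethoxyphenyl)iodonium 4-methylbenzenesulfonate | COc1cc(OC)c([I+]c2cc(Br)cc(Br)c2OC)c(OC)c1.Cc1ccc(cc1)S(=O)(=O)[O-] | intermediate
12 | [2-(benzyloxy)-3,4,6-tribromophenoxy](3,5-dibromo-2-methoxyphenyl)(2,4,6-trimethoxyphenyl)-λ3-iodane (not isolated) | COc1cc(OC)c(I(Oc2c(Br)cc(Br)c(Br)c2OCc2ccccc2)c2cc(Br)cc(Br)c2OC)c(OC)c1 | intermediate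
13 | 1-(benzyloxy)-2,3,5-tribromo-6-(3,5-dibromo-2-methoxyphenoxy)benzene | COc1c(Br)cc(Br)cc1Oc1c(Br)cc(Br)c(Br)c1OCc1ccccc1 | intermediate
14 | 2,3,5-tribromo-6-(3,5-dibromo-2-methoxyphenoxy)phenyl dichloroborinate (not isolated) | COc1c(Br)cc(Br)cc1Oc1c(Br)cc(Br)c(Br)c1OB(Cl)Cl | intermediate
15 | 2,3,5-tribromo-6-(3,5-dibromo-2-methoxyphenoxy)phenol | COc1c(Br)cc(Br)cc1Oc1c(Br)cc(Br)c(Br)c1O | target

**Step count.** Total steps: 8. Longest linear sequence: 5 (steps 1, 2, 3, 7, 8; the iodonium branch, steps 4, 5, 6, 7, 8, is equally long).

**Steps most likely to fail**

1. Step 1. Bromine may enter the same α-carbon twice or continue onto the ring once it is aromatic, so that positional control is lost, or the catechol may be over-oxidized to the o-quinone. The fallback replaces enol bromination by directed ortho-metalation. Because step 1 opens the route, no earlier numbered compound exists to set out from, and the detour sets out from commercial 1,2-dimethoxybenzene F1. Dilithiation at both positions ortho to the methoxy groups with n-BuLi/TMEDA in hexane/Et2O and quenching with 1,2-dibromotetrachloroethane should give 1,4-dibromo-2,3-dimethoxybenzene F2. BBr3 in CH2Cl2 (−78 °C → rt) then removes both methyl groups, and the sequence comes back to the route at compound 4.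

2. Step 7. Ligand exchange of the di-ortho-substituted, electron-poor phenoxide onto iodine may be slow, the spectator aryl may be transferred in part, or the salt may decompose under base. The fallback is an oxidative copper coupling (Chan–Lam). It sets out from compound 9: iodine–magnesium exchange with i-PrMgCl·LiCl at −40 °C (iodine exchanges far faster than bromine, and no halogen sits ortho to the new C–Mg bond), then B(OMe)3 and aqueous acid, should give (3,5-dibromo-2-methoxyphenyl)boronic acid F3. Coupling F3 with phenol 6 under Cu(OAc)2, pyridine, 4 Å molecular sieves, CH2Cl2, air, rt, where divalent copper does not insert into C–Br bonds, returns to the route at compound 13.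

3. Step 8. The methyl ether, flanked by bromine and the aryloxy group, may be cleaved along with the benzyl ether if the mixture warms, or the benzyl cation may re-add to the product ring. The fallback changes the protecting group to one removed by mild protic acid. It sets out from compound 4: MOMCl (1.0 equiv), i-Pr2NEt, CH2Cl2, 0 °C should give 3,6-dibromo-2-(methoxymethoxy)phenol F4. NBS in MeCN then gives 3,4,6-tribromo-2-(methoxymethoxy)phenol F5. Arylation with 11 under the conditions of step 7 gives 2,3,5-tribromo-6-(3,5-dibromo-2-methoxyphenoxy)phenyl methoxymethyl ether F6. HCl in MeOH at 40 °C then cleaves the acetal and returns to the route at compound 15.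

**Further compounds**

F1 | step 1 | 1,2-dimethoxybenzene (bought) | COc1ccccc1OC
F2 | step 1 | 1,4-dibromo-2,3-dimethoxybenzene | COc1c(Br)ccc(Br)c1OC
F3 | step 7 | (3,5-dibromo-2-methoxyphenyl)boronic acid | COc1c(Br)cc(Br)cc1B(O)O
F4 | step 8 | 3,6-dibromo-2-(methoxymethoxy)phenol | COCOc1c(Br)ccc(Br)c1O
F5 | step 8 | 3,4,6-tribromo-2-(methoxymethoxy)phenol | COCOc1c(Br)c(Br)cc(Br)c1O
F6 | step 8 | 2,3,5-tribromo-6-(3,5-dibromo-2-methoxyphenoxy)phenyl methoxymethyl ether | COCOc1c(Br)c(Br)cc(Br)c1Oc1cc(Br)cc(Br)c1OC
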